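## The problem

Target 25 is an achiral oligomer of seven benzene rings joined only through six diaryl ether oxygens and carrying eighteen free hydroxyls. It has no stereocentre, so nothing has to be set or relayed; the only stereochemical element in the route is the geometry of one enol ether in an open-chain intermediate. The rings are lettered A to G from the 2,4,6-trihydroxyphenoxy end, and position 1 of each of rings B to G is the carbon bound to the ether oxygen on the ring A side. Rings B and F then carry oxygens at 1, 3, 4 and 5, with the 4-oxygen (the ether to ring C or G) flanked by two oxygens. Rings C and E are pentaoxygenated, with adjacent aryloxy groups at positions 1 and 6, and ring D carries aryloxy groups at 1 and 5 and hydroxyls at 3 and 4. The task is therefore regiochemical: four of the six ether oxygens sit between two ortho substituents on one of their rings, and every ring is electron-rich and a poor partner for plain nucleophilic aromatic substitution. The free pyrogallol- and phloroglucinol-type rings oxidise in air, fastest as phenoxides, so the hydroxyls must stay masked to the end and the unmasking must spare the diaryl ethers. The enabling feature is ring B: its oxygens at B1, B3 and B5 alternate as in phloroglucinol and B4 carries a fourth. Its six carbons map onto a hexanoate in which the ester carbon is B5, C3 is B1 (bearing ring A as an enol ether), the ketone C5 is B3, and C6 is B4 (bearing ring C's oxygen). A Claisen condensation forming B4–B5 closes ring B with both flanking ethers already in place.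

## Retrosynthesis

**25 from 24.** The last operation removes sixteen O-methyl groups from 24, the heptamer that is methylated everywhere except at B3 and B5. Methyl ethers are chosen because they survive copper catalysis, peracid, amide bases and enolate chemistry, and because boron tribromide cleaves aryl methyl ethers while leaving diaryl ethers untouched. The building blocks with this masking are also commercial.

**24 from 23 (ring B).** Cutting B4–B5 opens ring B to the keto enoate 23, methyl (E)-3-(2,4,6-trimethoxyphenoxy)-5-oxo-6-aryloxyhex-2-enoate. The neighbouring cuts, at the two ether bonds of ring B, would require a leaving group at B4 between two oxygens and a coupling to the doubly ortho-substituted ring A. The Claisen cut avoids both hindered couplings and delivers B3 and B5 as free hydroxyls, which the target needs anyway. The forward step must favour C-acylation over lactonisation to a 2-pyrone and must not disturb the aryl enol ether.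

**23 from 21 and 18.** Cutting the bond between C4 and the ketone carbon C5 gives two pieces of very different size: crotonate 21, which carries ring A, and Weinreb amide 18, which carries rings C to G. The γ-lithiated form of 21 (dienolate 22) is the nucleophile. A Weinreb amide is preferred over an ester or acid chloride because its tetrahedral adduct holds until work-up, so the acidic product is never exposed to the dienolate.

**21 from 19 and 20.** The enol ether oxygen–carbon bond is cut to 2,4,6-trimethoxyphenol 19 and methyl but-2-ynoate 20, joined by a base-catalysed oxa-Michael addition. This puts the hindered ring A oxygen on carbon without any aryl coupling. The forward step must give the E isomer, in which the methyl group is cis to the ester.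

**18 from 16 and 17.** The O–CH2 bond is cut to pentamer phenol 16 and 2-chloro-N-methoxy-N-methylacetamide 17. A single Williamson alkylation installs the two-carbon acyl unit already as the Weinreb amide.

**16 from 13 and 6 (via 14 and 15).** The bond between ring D's oxygen and C6 is cut. The oxygen stays on the unhindered phenol 13, and ring C arrives as 2-bromo-3,4,5-trimethoxybenzaldehyde 6. The ortho formyl group activates the flanked bromide and afterwards becomes the C1 hydroxyl by Baeyer–Villiger oxidation of aldehyde 14 through formate 15. The opposite polarity would need the flanked C6 oxygen as a nucleophile toward an unactivated ring D halide.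

**13 from 9 and 10 (via 11 and 12).** The bond between ring E's oxygen and D5 is cut to phenol 9 and 3-bromo-4,5-dimethoxybenzaldehyde 10. The formyl group of 10 sits at D1, so oxidation of aldehyde 11 through formate 12 uncovers the next nucleophilic oxygen. Both partners carry one ortho substituent here, which makes this the most demanding of the four couplings.

**9 from 5 and 6 (via 7 and 8).** The bond between ring F's oxygen and E6 is cut in the same way as for ring C. Phenol 5 and bromide 6 give aldehyde 7, and formate 8 gives the E1 phenol 9. Rings C and E thus come from one commercial building block.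

**5 from 1 and 2 (via 3 and 4).** The bond between ring G's oxygen and F4 is cut to 3,4,5-trimethoxyphenol 1 and 4-bromo-3,5-dimethoxybenzaldehyde 2. The para formyl group activates the bromide between two methoxy groups, and oxidation of aldehyde 3 through formate 4 gives the F1 phenol 5. The whole CDEFG chain is therefore one repeated pair of operations: copper-catalysed etherification of the growing phenol with a bromobenzaldehyde, then aldehyde-to-phenol oxidation.

## Roads not taken

**Alternative 1:** The cut goes through both ether bonds of ring B, which would arrive as a dichloroarene bound to a cyclopentadienylruthenium cation, complex A1. In the forward direction the phenoxide of 19 would displace the unhindered chloride, and the phenoxide of the ring C catechol monobenzyl ether A2 would displace the chloride flanked by two methoxy groups. Irradiation in acetonitrile would then release the ABC trimer A3.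
- Merits: the metal makes an electron-rich chloroarene behave as a good substrate for nucleophilic aromatic substitution near room temperature. Both hindered ethers of ring B form without copper at high temperature, and no free resorcinol or pyrone competitor appears. In these respects it is cleaner than the Claisen closure chosen here.
- Weak points: ruthenium is used in stoichiometric amount, with separate complexation and photolytic release steps. The second substitution takes place on a complex already deactivated by one aryloxy donor, at the most hindered carbon, with an ortho-substituted phenoxide. A3 is only a trimer: after debenzylation the flanked C6 oxygen would have to be joined to a DEFG aryl halide with no activating group, the hindered coupling that the chosen chain avoids.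
- Comparison: the chosen plan offers base-metal catalysis throughout and a ring B closure from a chain that already holds both aryloxy groups. It pays with a pyrone competitor.

**Alternative 2:** The cut goes through both ether bonds of ring D, with 2,4,6-trifluorobenzaldehyde A4 as linchpin. The ABC phenol A5 would displace the para fluoride, and the EFG phenol 9 (also an intermediate of the present route) would displace an ortho fluoride, giving the heptamer skeleton A6 in one pot.
- Merits: it is the most convergent plan (three rings, one ring, three rings), needs no metal, and would give a much shorter longest linear sequence than the chosen route.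
- Weak points: the first substitution must distinguish para from ortho fluoride. The nucleophilic oxygen of A5 lies between an aryloxy and a methoxy group. Each aryloxy group introduced deactivates the ring toward the next substitution. A6 still lacks both ring D oxygens: the last fluoride must be exchanged for an oxygen nucleophile on a ring by then electron-rich, and the aldehyde must be oxidised to a phenol. A5 also contains ring B, which needs its own solution.
- Comparison: the chosen plan is longer and linear, but every carbon–oxygen bond is formed at a single bromide with no positional ambiguity, and ring D's methoxy groups come ready-made in 10.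

**Alternative 3:** The cut replaces the two ether bonds at ring E (to D and to F) by ester groups. The depside A7 would lose two molecules of carbon monoxide under zerovalent nickel from Ni(cod)2 with the diphosphine dcypt, giving the DEFG tetramer A8.
- Merits: esterification of hindered phenols is easy where etherification is not. If the extrusion worked twice, two copper couplings and two oxidations of the chosen route would shrink to two acylations and one catalytic step, a real gain in step economy.
- Weak points: decarbonylative etherification is secure mainly for esters of azine carboxylic acids. Here the acyl groups are electron-rich benzoyl units, one of them ortho-substituted, and one phenolic oxygen is flanked on both sides. Two extrusions are needed in one molecule at high temperature, and the released carbon monoxide binds the catalyst. A8 (the benzyl ether of 13) still needs ring C and the ring A–B part.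
- Comparison: the chosen plan uses only well-understood etherifications with activated bromides, at the price of more steps.

Key step: step 12

Assumption: all hydroxyls are carried as methyl ethers, which only the last step removes; compounds 1, 2, 6, 10, 17, 19 and 20 are taken as purchasable.

## Route

Step 1
Reactants: 1 3,4,5-trimethoxyphenol; 2 4-bromo-3,5-dimethoxybenzaldehyde
Product: 3 FG aldehyde (3,5-dimethoxy-4-(3,4,5-trimethoxyphenoxy)benzaldehyde)
Conditions: CuI (10 mol %), picolinic acid (20 mol %), K3PO4, DMSO, 90 °C
Reagents that add atoms: none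
Why: Ullmann-type diaryl ether synthesis with monovalent copper; the bromide of 2 is activated by the para formyl group and the phenol is electron-rich and unhindered, while the picolinate ligand is suited to an ortho-disubstituted halide. The formyl group is carried on as the latent F1 oxygen.

Step 2
Reactants: 3 FG aldehyde
Product: 5 FG phenol (3,5-dimethoxy-4-(3,4,5-trimethoxyphenoxy)phenol), via FG aryl formate 4 (not isolated)
Conditions: mCPBA, CH2Cl2, 0 °C to rt; then K2CO3, MeOH, rt
Reagents that add atoms: meta-chloroperbenzoic acid (mCPBA), OOC(=O)c1cccc(Cl)c1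
Why: Baeyer–Villiger (Dakin-type) oxidation; the electron-rich aryl group with its para aryloxy donor migrates in preference to hydride, and methanolysis of the formate frees the phenol.

Step 3
Reactants: 5 FG phenol; 6 2-bromo-3,4,5-trimethoxybenzaldehyde
Product: 7 EFG aldehyde (2-[3,5-dimethoxy-4-(3,4,5-trimethoxyphenoxy)phenoxy]-3,4,5-trimethoxybenzaldehyde)
Conditions: CuI (10 mol %), picolinic acid (20 mol %), K3PO4, DMSO, 90 °C
Reagents that add atoms: none
Why: Ullmann coupling in which the ortho formyl group activates the flanked bromide and can chelate copper; the phenol has two free ortho positions. This forms the ether from ring F's oxygen to E6.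

Step 4
Reactants: 7 EFG aldehyde
Product: 9 EFG phenol (2-[3,5-dimethoxy-4-(3,4,5-trimethoxyphenoxy)phenoxy]-3,4,5-trimethoxyphenol), via EFG aryl formate 8 (not isolated)
Conditions: mCPBA, CH2Cl2, 0 °C to rt; then K2CO3, MeOH, rt
Reagents that add atoms: meta-chloroperbenzoic acid (mCPBA), OOC(=O)c1cccc(Cl)c1
Why: Baeyer–Villiger oxidation with aryl migration favoured by the ortho aryloxy and para methoxy donors; formate methanolysis uncovers the E1 hydroxyl.

Step 5
Reactants: 9 EFG phenol; 10 3-bromo-4,5-dimethoxybenzaldehyde
Product: 11 DEFG aldehyde (3,4-dimethoxy-5-(EFG-oxy)benzaldehyde, the EFG group being 9 joined through its phenol oxygen)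
Conditions: CuI (20 mol %), picolinic acid (40 mol %), K3PO4, DMSO, 100 °C
Reagents that add atoms: none
Why: Ullmann coupling of an ortho-aryloxy phenol with an ortho-methoxy aryl bromide, the pairing known from 4-O-5-type diaryl ethers; ligand-accelerated copper catalysis tolerates one ortho substituent on each partner. This forms the ether from ring E's oxygen to D5.

Step 6
Reactants: 11 DEFG aldehyde
Product: 13 DEFG phenol (3,4-dimethoxy-5-(EFG-oxy)phenol), via DEFG aryl formate 12 (not isolated)
Conditions: mCPBA, CH2Cl2, 0 °C to rt; then K2CO3, MeOH, rt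
Reagents that add atoms: meta-chloroperbenzoic acid (mCPBA), OOC(=O)c1cccc(Cl)c1
Why: Baeyer–Villiger oxidation of a 3,4,5-trioxygenated benzaldehyde, whose para methoxy group secures aryl migration; methanolysis gives the unhindered D1 phenol.

Step 7
Reactants: 13 DEFG phenol; 6 2-bromo-3,4,5-trimethoxybenzaldehyde
Product: 14 CDEFG aldehyde (3,4,5-trimethoxy-2-(DEFG-oxy)benzaldehyde, the DEFG group being 13 joined through its phenol oxygen)
Conditions: CuI (10 mol %), picolinic acid (20 mol %), K3PO4, DMSO, 90 °C
Reagents that add atoms: none
Why: The same ortho-formyl-activated Ullmann coupling as in step 3, again with a phenol free at both ortho positions. This forms the ether from ring D's oxygen to C6.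

Step 8
Reactants: 14 CDEFG aldehyde
Product: 16 CDEFG phenol (3,4,5-trimethoxy-2-(DEFG-oxy)phenol), via CDEFG aryl formate 15 (not isolated)
Conditions: mCPBA, CH2Cl2, 0 °C to rt; then K2CO3, MeOH, rt
Reagents that add atoms: meta-chloroperbenzoic acid (mCPBA), OOC(=O)c1cccc(Cl)c1
Why: Baeyer–Villiger oxidation as in step 4 (ortho aryloxy and para methoxy donors), followed by formate methanolysis to the C1 hydroxyl.

Step 9
Reactants: 16 CDEFG phenol; 17 2-chloro-N-methoxy-N-methylacetamide
Product: 18 Weinreb amide (N-methoxy-N-methyl-2-(CDEFG-oxy)acetamide, the CDEFG group being 16 joined through its phenol oxygen)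
Conditions: K2CO3, KI (cat.), DMF, 60 °C
Reagents that add atoms: none
Why: Williamson ether synthesis, an SN2 displacement of the α-chloro amide by the phenoxide with iodide catalysis; it installs the acyl donor for step 11 in one operation.

Step 10
Reactants: 19 2,4,6-trimethoxyphenol; 20 methyl but-2-ynoate
Product: 21 methyl (E)-3-(2,4,6-trimethoxyphenoxy)but-2-enoate
Conditions: K2CO3 (20 mol %), DMF, 80 °C
Reagents that add atoms: none
Why: Base-catalysed oxa-Michael addition of a phenoxide to an alkynoate; reversible addition and elimination at this temperature should lead to the more stable E enol ether, with the aryloxy group trans to the ester and the methyl group cis to it.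

Step 11
Reactants: 21 methyl (E)-3-(2,4,6-trimethoxyphenoxy)but-2-enoate (2 equiv); 18 Weinreb amide
Product: 23 methyl (E)-3-(2,4,6-trimethoxyphenoxy)-5-oxo-6-(CDEFG-oxy)hex-2-enoate, via lithium dienolate 22 (not isolated)
Conditions: LiN(i-Pr)2, THF, −78 °C; then 18, −78 to −40 °C; sat. aq. NH4Cl at −78 °C
Reagents that add atoms: none
Why: γ-Deprotonation of an E β-oxy crotonate and reaction of the vinylogous enolate at its γ carbon, as in kawain-type lactone syntheses, here as a Weinreb ketone synthesis. The chelated tetrahedral adduct releases the ketone only on quench, so the acidic product never meets the dienolate, and cold neutral work-up avoids lactonisation.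

Step 12
Reactants: 23 methyl (E)-3-(2,4,6-trimethoxyphenoxy)-5-oxo-6-(CDEFG-oxy)hex-2-enoate
Product: 24 heptamer with free B3 and B5 hydroxyls and sixteen methyl ethers
Conditions: LiN(SiMe3)2 (3.5 equiv), THF, −78 °C to 50 °C; then aq. HCl to pH 3
Reagents that add atoms: none
Why: This is an intramolecular Claisen (Dieckmann-type) condensation of a masked triketide, the reaction class by which 3,5-dioxohexanoate esters and their 3-O-alkyl enol ethers give phloroglucinols and 5-alkoxyresorcinols under base. The first equivalent of base removes the C4 proton between ketone and enol ether. Excess base, with HN(SiMe3)2 as proton shuttle, gives access to the enolate at C6, as the dianion or as the C6 mono-enolate tautomer; the aryloxy group of ring C raises the acidity at this carbon. C6 attacks the ester carbonyl in a 6-(enolendo)-exo-trig closure that forms B4–B5, methoxide leaves, and the cyclohexadienone loses the B4 proton to become the aromatic bis-phenoxide, which makes the sequence irreversible. No stereocentre is formed. The selectivity needed is C-acylation over O-acylation to a 2-pyrone: the middle oxygen is blocked as the aryl enol ether, the base is non-nucleophilic so the ring A aryloxide at C3 is not exchanged, and only the C-acylation path ends in an aromatic sink. The E enol ether holds the ester and the ketone arm cis; if the geometry scrambles through the dienolate, only the E form can close, so both isomers converge.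

Step 13
Reactants: 24 heptamer with free B3 and B5 hydroxyls
Product: 25 target heptamer (CNP0130704.0)
Conditions: BBr3 (excess), CH2Cl2, −78 °C to rt; MeOH then H2O, under argon
Reagents that add atoms: none
Why: Lewis acid-mediated cleavage of aryl methyl ethers, in which bromide attacks the methyl group of the boron-complexed ether; diaryl ether bonds offer no carbon open to SN2 attack and should stay intact. Sixteen methyl groups are removed, and B3 and B5 are already free.

## Compound list

1 | 3,4,5-trimethoxyphenol | COc1cc(O)cc(OC)c1OC | starting material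
2 | 4-bromo-3,5-dimethoxybenzaldehyde | COc1cc(C=O)cc(OC)c1Br | starting material
3 | FG aldehyde, 3,5-dimethoxy-4-(3,4,5-trimethoxyphenoxy)benzaldehyde | COc1cc(C=O)cc(OC)c1Oc1cc(OC)c(OC)c(OC)c1 | intermediate
4 | FG aryl formate, 3,5-dimethoxy-4-(3,4,5-trimethoxyphenoxy)phenyl formate | COc1cc(OC=O)cc(OC)c1Oc1cc(OC)c(OC)c(OC)c1 | intermediate (not isolated)
5 | FG phenol, 3,5-dimethoxy-4-(3,4,5-trimethoxyphenoxy)phenol | COc1cc(O)cc(OC)c1Oc1cc(OC)c(OC)c(OC)c1 | intermediate
6 | 2-bromo-3,4,5-trimethoxybenzaldehyde | COc1cc(C=O)c(Br)c(OC)c1OC | starting material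
7 | EFG aldehyde, 2-[3,5-dimethoxy-4-(3,4,5-trimethoxyphenoxy)phenoxy]-3,4,5-trimethoxybenzaldehyde | COc1cc(C=O)c(Oc2cc(OC)c(Oc3cc(OC)c(OC)c(OC)c3)c(OC)c2)c(OC)c1OC | intermediate
8 | EFG aryl formate, formate ester of 9 | COc1cc(OC=O)c(Oc2cc(OC)c(Oc3cc(OC)c(OC)c(OC)c3)c(OC)c2)c(OC)c1OC | intermediate (not isolated)
9 | EFG phenol, 2-[3,5-dimethoxy-4-(3,4,5-trimethoxyphenoxy)phenoxy]-3,4,5-trimethoxyphenol | COc1cc(O)c(Oc2cc(OC)c(Oc3cc(OC)c(OC)c(OC)c3)c(OC)c2)c(OC)c1OC | intermediate
10 | 3-bromo-4,5-dimethoxybenzaldehyde | COc1cc(C=O)cc(Br)c1OC | starting material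
11 | DEFG aldehyde, 3,4-dimethoxy-5-(EFG-oxy)benzaldehyde | COc1cc(C=O)cc(Oc2cc(OC)c(OC)c(OC)c2Oc2cc(OC)c(Oc3cc(OC)c(OC)c(OC)c3)c(OC)c2)c1OC | intermediate
12 | DEFG aryl formate, formate ester of 13 | COc1cc(OC=O)cc(Oc2cc(OC)c(OC)c(OC)c2Oc2cc(OC)c(Oc3cc(OC)c(OC)c(OC)c3)c(OC)c2)c1OC | intermediate (not isolated)
13 | DEFG phenol, 3,4-dimethoxy-5-(EFG-oxy)phenol | COc1cc(O)cc(Oc2cc(OC)c(OC)c(OC)c2Oc2cc(OC)c(Oc3cc(OC)c(OC)c(OC)c3)c(OC)c2)c1OC | intermediate
14 | CDEFG aldehyde, 3,4,5-trimethoxy-2-(DEFG-oxy)benzaldehyde | COc1cc(C=O)c(Oc2cc(OC)c(OC)c(Oc3cc(OC)c(OC)c(OC)c3Oc3cc(OC)c(Oc4cc(OC)c(OC)c(OC)c4)c(OC)c3)c2)c(OC)c1OC | intermediate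
15 | CDEFG aryl formate, formate ester of 16 | COc1cc(OC=O)c(Oc2cc(OC)c(OC)c(Oc3cc(OC)c(OC)c(OC)c3Oc3cc(OC)c(Oc4cc(OC)c(OC)c(OC)c4)c(OC)c3)c2)c(OC)c1OC | intermediate (not isolated)
16 | CDEFG phenol, 3,4,5-trimethoxy-2-(DEFG-oxy)phenol | COc1cc(O)c(Oc2cc(OC)c(OC)c(Oc3cc(OC)c(OC)c(OC)c3Oc3cc(OC)c(Oc4cc(OC)c(OC)c(OC)c4)c(OC)c3)c2)c(OC)c1OC | intermediate
17 | 2-chloro-N-methoxy-N-methylacetamide | CON(C)C(=O)CCl | starting material
18 | Weinreb amide, N-methoxy-N-methyl-2-(CDEFG-oxy)acetamide | CON(C)C(=O)COc1cc(OC)c(OC)c(OC)c1Oc1cc(OC)c(OC)c(Oc2cc(OC)c(OC)c(OC)c2Oc2cc(OC)c(Oc3cc(OC)c(OC)c(OC)c3)c(OC)c2)c1 | intermediate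
19 | 2,4,6-trimethoxyphenol | COc1cc(OC)c(O)c(OC)c1 | starting material
20 | methyl but-2-ynoate | CC#CC(=O)OC | starting material
21 | methyl (E)-3-(2,4,6-trimethoxyphenoxy)but-2-enoate | COC(=O)/C=C(/Oc1c(OC)cc(OC)cc1OC)C | intermediate
22 | lithium dienolate of 21, lithium 1-methoxy-3-(2,4,6-trimethoxyphenoxy)buta-1,3-dien-1-olate | [Li+].[O-]C(OC)=CC(=C)Oc1c(OC)cc(OC)cc1OC | intermediate (not isolated)
23 | methyl (E)-3-(2,4,6-trimethoxyphenoxy)-5-oxo-6-(CDEFG-oxy)hex-2-enoate | COC(=O)/C=C(/Oc1c(OC)cc(OC)cc1OC)CC(=O)COc1cc(OC)c(OC)c(OC)c1Oc1cc(OC)c(OC)c(Oc2cc(OC)c(OC)c(OC)c2Oc2cc(OC)c(Oc3cc(OC)c(OC)c(OC)c3)c(OC)c2)c1 | intermediate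
24 | heptamer, hexadeca-O-methyl, free hydroxyls at B3 and B5 | COc1cc(OC)c(Oc2cc(O)c(Oc3cc(OC)c(OC)c(OC)c3Oc3cc(OC)c(OC)c(Oc4cc(OC)c(OC)c(OC)c4Oc4cc(OC)c(Oc5cc(OC)c(OC)c(OC)c5)c(OC)c4)c3)c(O)c2)c(OC)c1 | intermediate
25 | CNP0130704.0, the free heptamer | Oc1cc(O)c(Oc2cc(O)c(Oc3cc(O)c(O)c(O)c3Oc3cc(O)c(O)c(Oc4cc(O)c(O)c(O)c4Oc4cc(O)c(Oc5cc(O)c(O)c(O)c5)c(O)c4)c3)c(O)c2)c(O)c1 | target

## Step count and risks

Total steps: 13. Longest linear sequence: 12 (steps 1 to 9, then 11, 12 and 13); step 10 is a one-step side branch.

**Step 12 (key step).** The C4 dienolate delocalises into the ester and lowers its electrophilicity. Ring closure may therefore be slow, and on heating the chain may lactonise through the ketone enolate oxygen to a 2-pyrone or lose the ring A aryloxide by addition–elimination of released methoxide. The fallback builds ring B by the etherification logic of the rest of the chain. It sets out from 16 and rejoins the route at 25. Phenol 16 would be coupled with bromide 2 (CuI, picolinic acid, K3PO4, DMSO) to give the hexamer aldehyde F1. Baeyer–Villiger oxidation with mCPBA would pass through the hexamer aryl formate F2 (not isolated), and methanolysis would give the hexamer phenol F3 with a free B1 hydroxyl. Ullmann coupling of F3 with commercial 2-bromo-1,3,5-trimethoxybenzene would give the permethylated heptamer F4, and boron tribromide would convert F4 into 25.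

**Step 11.** The lithium dienolate 22 may expel 2,4,6-trimethoxyphenoxide (retro-oxa-Michael fragmentation toward the allenoate) before it is acylated. It may also act as a base toward the OCH2 group of 18, and the product may lactonise during work-up. The fallback avoids the β-aryloxy dienolate; it sets out from 18 and rejoins at 23. The dianion of methyl acetoacetate (NaH, then n-BuLi) would be acylated with 18 to give the triketide ester F5. DBU in hot toluene would close F5 to the 4-hydroxy-2-pyrone F6, and P2O5 with Bu4NBr would convert this into the 4-bromo-2-pyrone F7. Addition–elimination with 19 and K2CO3 in DMF would give the 4-aryloxy-2-pyrone F8. Ring opening of F8 with Mg(OMe)2 in methanol would deliver 23 with the E geometry fixed by the former ring.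

**Step 5.** With an ortho substituent on each partner, ligand exchange and oxidative addition at copper may be slow, so that protodebromination of 10 outruns coupling. The fallback reverses the role of ring D; it sets out from 10 and rejoins at 11. Miyaura borylation of 10 with B2(OH)4 (Pd(OAc)2, XPhos, KOAc, ethanol) would give (5-formyl-2,3-dimethoxyphenyl)boronic acid F9. Chan–Evans–Lam coupling of F9 with phenol 9 (Cu(OAc)2, pyridine, 4 Å molecular sieves, CH2Cl2, air, rt), an oxidative coupling at divalent copper, would then give 11.

**Step 13.** Sixteen ether cleavages in one molecule may stop short, leaving partly methylated material, and the free polyphenol may oxidise in air during isolation. The fallback isolates the product in protected form; it sets out from 24 and rejoins at 25. The crude product of the boron tribromide reaction would be acetylated directly (Ac2O, pyridine) to the octadecaacetate F10, which is stable to air and can be purified by chromatography, with under-demethylated fractions returned to boron tribromide. Acid methanolysis of F10 (HCl in MeOH, argon) would then release 25 without exposing it to base.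

## Further compounds

F1 | step 12 | hexamer aldehyde, 3,5-dimethoxy-4-(CDEFG-oxy)benzaldehyde | COc1cc(C=O)cc(OC)c1Oc1cc(OC)c(OC)c(OC)c1Oc1cc(OC)c(OC)c(Oc2cc(OC)c(OC)c(OC)c2Oc2cc(OC)c(Oc3cc(OC)c(OC)c(OC)c3)c(OC)c2)c1
F2 | step 12 | hexamer aryl formate, formate ester of F3 | COc1cc(OC=O)cc(OC)c1Oc1cc(OC)c(OC)c(OC)c1Oc1cc(OC)c(OC)c(Oc2cc(OC)c(OC)c(OC)c2Oc2cc(OC)c(Oc3cc(OC)c(OC)c(OC)c3)c(OC)c2)c1
F3 | step 12 | hexamer phenol, 3,5-dimethoxy-4-(CDEFG-oxy)phenol | COc1cc(O)cc(OC)c1Oc1cc(OC)c(OC)c(OC)c1Oc1cc(OC)c(OC)c(Oc2cc(OC)c(OC)c(OC)c2Oc2cc(OC)c(Oc3cc(OC)c(OC)c(OC)c3)c(OC)c2)c1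
F4 | step 12 | permethylated heptamer (octadeca-O-methyl ether of 25) | COc1cc(OC)c(Oc2cc(OC)c(Oc3cc(OC)c(OC)c(OC)c3Oc3cc(OC)c(OC)c(Oc4cc(OC)c(OC)c(OC)c4Oc4cc(OC)c(Oc5cc(OC)c(OC)c(OC)c5)c(OC)c4)c3)c(OC)c2)c(OC)c1
F5 | step 11 | methyl 3,5-dioxo-6-(CDEFG-oxy)hexanoate | COC(=O)CC(=O)CC(=O)COc1cc(OC)c(OC)c(OC)c1Oc1cc(OC)c(OC)c(Oc2cc(OC)c(OC)c(OC)c2Oc2cc(OC)c(Oc3cc(OC)c(OC)c(OC)c3)c(OC)c2)c1
F6 | step 11 | 4-hydroxy-6-[(CDEFG-oxy)methyl]-2H-pyran-2-one | O=C1C=C(O)C=C(COc2cc(OC)c(OC)c(OC)c2Oc2cc(OC)c(OC)c(Oc3cc(OC)c(OC)c(OC)c3Oc3cc(OC)c(Oc4cc(OC)c(OC)c(OC)c4)c(OC)c3)c2)O1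
F7 | step 11 | 4-bromo-6-[(CDEFG-oxy)methyl]-2H-pyran-2-one | O=C1C=C(Br)C=C(COc2cc(OC)c(OC)c(OC)c2Oc2cc(OC)c(OC)c(Oc3cc(OC)c(OC)c(OC)c3Oc3cc(OC)c(Oc4cc(OC)c(OC)c(OC)c4)c(OC)c3)c2)O1
F8 | step 11 | 4-(2,4,6-trimethoxyphenoxy)-6-[(CDEFG-oxy)methyl]-2H-pyran-2-one | O=C1C=C(Oc2c(OC)cc(OC)cc2OC)C=C(COc2cc(OC)c(OC)c(OC)c2Oc2cc(OC)c(OC)c(Oc3cc(OC)c(OC)c(OC)c3Oc3cc(OC)c(Oc4cc(OC)c(OC)c(OC)c4)c(OC)c3)c2)O1
F9 | step 5 | (5-formyl-2,3-dimethoxyphenyl)boronic acid | COc1cc(C=O)cc(B(O)O)c1OC
F10 | step 13 | octadecaacetate of 25 | CC(=O)Oc1cc(OC(C)=O)c(Oc2cc(OC(C)=O)c(Oc3cc(OC(C)=O)c(OC(C)=O)c(OC(C)=O)c3Oc3cc(OC(C)=O)c(OC(C)=O)c(Oc4cc(OC(C)=O)c(OC(C)=O)c(OC(C)=O)c4Oc4cc(OC(C)=O)c(Oc5cc(OC(C)=O)c(OC(C)=O)c(OC(C)=O)c5)c(OC(C)=O)c4)c3)c(OC(C)=O)c2)c(OC(C)=O)c1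
A1 | alternative 1 | [CpRu(η6-2,5-dichloro-1,3-dimethoxybenzene)]PF6 | COc1cc(Cl)cc(OC)c1Cl.[Ru+2].c1cc[cH-]c1.F[P-](F)(F)(F)(F)F
A2 | alternative 1 | 2-(benzyloxy)-3,4,5-trimethoxyphenol | COc1cc(O)c(OCc2ccccc2)c(OC)c1OC
A3 | alternative 1 | ABC trimer, permethylated, benzyl ether at the ring C oxygen that joins ring D | COc1cc(OC)c(Oc2cc(OC)c(Oc3cc(OC)c(OC)c(OC)c3OCc3ccccc3)c(OC)c2)c(OC)c1
A4 | alternative 2 | 2,4,6-trifluorobenzaldehyde | O=Cc1c(F)cc(F)cc1F
A5 | alternative 2 | ABC phenol, 2,3,4-trimethoxy-6-[2,6-dimethoxy-4-(2,4,6-trimethoxyphenoxy)phenoxy]phenol | Oc1c(OC)c(OC)c(OC)cc1Oc1c(OC)cc(Oc2c(OC)cc(OC)cc2OC)cc1OC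
A6 | alternative 2 | heptamer skeleton with ring D as a 2-fluoro-4,6-bis(aryloxy)benzaldehyde | O=Cc1c(F)cc(Oc2c(OC)c(OC)c(OC)cc2Oc2c(OC)cc(Oc3c(OC)cc(OC)cc3OC)cc2OC)cc1Oc1cc(OC)c(OC)c(OC)c1Oc1cc(OC)c(Oc2cc(OC)c(OC)c(OC)c2)c(OC)c1
A7 | alternative 3 | depside, 5-(benzyloxy)-2,3-dimethoxyphenyl 2-{[3,5-dimethoxy-4-(3,4,5-trimethoxyphenoxy)benzoyl]oxy}-3,4,5-trimethoxybenzoate | c1ccccc1COc1cc(OC)c(OC)c(OC(=O)c2cc(OC)c(OC)c(OC)c2OC(=O)c2cc(OC)c(Oc3cc(OC)c(OC)c(OC)c3)c(OC)c2)c1
A8 | alternative 3 | DEFG tetramer, permethylated, D1 oxygen as benzyl ether | c1ccccc1COc1cc(OC)c(OC)c(Oc2cc(OC)c(OC)c(OC)c2Oc2cc(OC)c(Oc3cc(OC)c(OC)c(OC)c3)c(OC)c2)c1
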